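All constants stand for no real mixture; the result is computed.

Whatever happens in these flasks, starting material plus product stays at its charge, and free enzyme, unfolded enzyme and spent catalyst together stay at theirs.

| flask | starting material | free enzyme | temperature | time |
|---|---|---|---|---|
| violet | 5.0 mM | 0.05 mol% | 5 °C | 25 s |
| ochre | 5.0 mM | 0.05 mol% | 30 °C | 25 s |

    free enzyme → unfolded enzyme (k1 = 0.0021 s⁻¹, Ea1 = 259 kJ mol⁻¹)
    starting material + free enzyme → product + free enzyme, rate k2*[starting material]^2*[free enzyme]/(1 + ([starting material]/Kh2)^2) (Kh2 = 5.0 mM, k2 = 6.8 × 10⁶ L² mol⁻² s⁻¹, Ea2 = 11.0 kJ mol⁻¹)
    free enzyme → spent catalyst (k3 = 0.18 s⁻¹, Ea3 = 76.0 kJ mol⁻¹)
    (constants at 30 °C)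

- constants are those at 30 °C; use the activation energies for any other temperature

1. the flask that comes out highest in amount of product, in percent of the starting material charged, or "all alike" when all lie within 1.5 percentage points (violet / ochre / all alike)
2. product at the end, in percent of the starting material charged, violet
3. product at the end, in percent of the starting material charged, ochre

The ledger therefore has two columns. Starting material stands as itself or as product, and the enzyme charge, 0.00250 mM, moves from free to lost. The making of product and both losses of enzyme each run in proportion to free enzyme, so dividing one rate by the other cancels free enzyme and time together. This leaves a fixed relation between starting material left and enzyme-seconds served.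

The enzyme-seconds come first. Free enzyme decays with the sum of its two loss constants, and its working time is the fraction lost by the end divided by that sum. In ochre the sum is 0.182 s⁻¹, so the working time is 5.43 s. Cooling to violet's 5 °C slows the loss to spent catalyst 15-fold, the loss to unfolded enzyme 10000-fold, and the making of product 1.5-fold. The sum in violet is then 0.0120 s⁻¹, and the working time 21.6 s, longer than ochre's.

Multiplying the rate constant of the making, the two charges and the working time gives a pure number, 1.24 in violet and 0.462 in ochre. This is the enzyme's budget, a measure of the turnover that free enzyme pays for.

The books close by this rule: the reciprocal of the fraction left, less one, plus the square of the charge over Kh times the fraction gone, equals the budget. Here the charge equals Kh, so the budget is simply the reciprocal of the fraction left minus that fraction. By this reckoning, violet's column closes at 44.4 % product and ochre's at 20.5 % product, the rest of each charge standing as starting material.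

The forecast names violet, with 44.3 % there and 20.5 % in ochre, against this reckoning's 44.4 % and 20.5 %. Its grounds: “That longer lifetime far outweighs the roughly one-third drop”.

The simulation puts violet highest, with 44.4 % against 20.5 % in ochre. Violet's budget stands 2.68 times ochre's, and the largest single effect on the gap in product is what temperature does to the loss to spent catalyst: without that effect, ochre minus violet moves from −24 percentage points to 11 points. A neighbour like violet, but with 12 mM of starting material at the same loading, has a budget of 7.15. The rule, with the square of its charge over Kh at 5.76, gives 74.2 % product, and that flask reads 74.2 %.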